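**Plan**

- Numbering as in azulene: C3 is the carbinol carbon with the isopropyl group, C3a and C8a are the ring-fusion carbons (methyl on C8a), C4 is the ester carbon, and C6=C7 is the alkene (methyl on C6).
- Retrosynthesis: cut the vanillate C–O bond; take C4–OH back to the C4 ketone and C6–CH3 back to an enol triflate; then cut C4–C5 and C8–C8a together. The cyclopentene that remains goes back to (S)-terpinen-4-ol by ring contraction.
- Enabling feature: the seven-membered ring is a C4(O)–C3a–C8a three-carbon unit joined to a C5–C6=C7–C8 four-carbon unit. This is the retron of a siloxy-divinylcyclopropane oxy-Cope, i.e. a Brook-mediated (3+4) annulation of an acylsilane with the dienolate of methyl vinyl ketone. O3 and O4 are 1,3-related, so one silicon atom can carry both.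
- Forward order: five-membered ring first (ozonolysis, aldol condensation), then a temporary oxasilolane ring, then the seven-membered ring in the key step, then methyl, ketol, diol and ester.
- Stereochemistry: C3 comes from terpinen-4-ol; C8a from the silicon bridge in the key step; C3a from protonation and equilibration of the ketol; C4 from hydroxyl-directed hydride delivery.

Key step: step 6

Remark: [(diethylamino)diphenylsilyl]lithium is used as a reagent prepared beforehand from Ph2SiCl2, Et2NH and lithium in THF.

**Route**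

Step 1
Reactants: 1 (S)-terpinen-4-ol
Product: 2 triethyl{[(1S)-4-methyl-1-(propan-2-yl)cyclohex-3-en-1-yl]oxy}silane
Conditions: TESOTf, 2,6-lutidine, CH2Cl2, −78 °C to 0 °C
Reagents that add atoms: triethylsilyl trifluoromethanesulfonate, CC[Si](CC)(CC)OS(=O)(=O)C(F)(F)F
Why: Silylation of a tertiary alcohol with a silyl triflate and a hindered pyridine base is routine, touches no stereocentre, and blocks retro-aldol and dehydration of the β-hydroxy aldehyde that step 2 would otherwise expose.

Step 2
Reactants: 2 triethylsilyl ether of terpinen-4-ol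
Product: 4 (3S)-6-oxo-3-(propan-2-yl)-3-[(triethylsilyl)oxy]heptanal, via ozonide 3 (not isolated)
Conditions: O3, CH2Cl2, −78 °C; then Me2S, −78 °C to rt
Reagents that add atoms: ozone, [O-][O+]=O
Why: Ozonolysis with reductive work-up (Criegee mechanism) cleaves the only alkene to the 1,6-keto aldehyde and leaves the quaternary C–O stereocentre untouched.

Step 3
Reactants: 4 keto aldehyde
Product: 6 (5R)-5-hydroxy-2-methyl-5-(propan-2-yl)cyclopent-1-ene-1-carbaldehyde, via silyl-protected enal 5 (not isolated)
Conditions: piperidine (cat.), AcOH (cat.), benzene, 60 °C; then 1 M HCl, THF, rt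
Reagents that add atoms: none
Why: Amine/acid-catalysed intramolecular aldol condensation (the enamine of the aldehyde adds 5-exo to the methyl ketone, then water is lost from the new carbinol, the silyloxy group being the poorer leaving group) contracts the ring to the cyclopentene carbaldehyde, and dilute acid then frees the tertiary alcohol without creating a stereocentre.

Step 4
Reactants: 6 hydroxy enal
Product: 8 (1R)-6-methyl-3,3-diphenyl-1-(propan-2-yl)-2-oxa-3-silabicyclo[3.3.0]oct-5-en-4-ol, via dilithium adduct 7 (not isolated)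
Conditions: LiN(SiMe3)2, THF, −78 °C; (Et2N)Ph2SiLi, −78 °C; then AcOH, −78 °C to rt
Reagents that add atoms: [(diethylamino)diphenylsilyl]lithium, [Li][Si](N(CC)CC)(c1ccccc1)c1ccccc1
Why: 1,2-Addition of a silyllithium to an aldehyde (conjugate addition is blocked by the fully substituted β-carbon) gives the α-silyl carbinol, and on protonation the Si–N bond is alcoholysed by the neighbouring tertiary hydroxyl to close the five-membered oxasilolane; the new carbinol centre forms as a mixture and is erased in step 5.

Step 5
Reactants: 8 cyclic α-silyl carbinol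
Product: 9 (1R)-6-methyl-3,3-diphenyl-1-(propan-2-yl)-2-oxa-3-silabicyclo[3.3.0]oct-5-en-4-one
Conditions: Dess–Martin periodinane, CH2Cl2, 0 °C to rt
Reagents that add atoms: none
Why: Dess–Martin oxidation of an α-silyl carbinol is a standard entry to acylsilanes, avoids the base that could trigger a Brook shift, and removes the carbinol stereocentre.

Step 6
Reactants: 9 cyclic acylsilane; 10 2-(trimethylsilyloxy)buta-1,3-diene
Product: 15 (3R,8aR)-8a-methyl-3-(propan-2-yl)-3,4-[(diphenylsilanediyl)bis(oxy)]-1,2,3,5,8,8a-hexahydroazulen-6-yl trifluoromethanesulfonate, via lithium buta-1,3-dien-2-olate 11 (not isolated), via carbonyl adduct alkoxide 12 (not isolated), via bridged cyclopropanolate 13 (not isolated), via bridged lithium enolate 14 (not isolated)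
Conditions: MeLi, THF, 0 °C (10 to 11); then 9, −80 to −30 °C; then N-(5-chloropyridin-2-yl)bis(trifluoromethanesulfonimide), −78 to 0 °C
Reagents that add atoms: N-(5-chloropyridin-2-yl)bis(trifluoromethanesulfonimide), Clc1ccc(nc1)N(S(=O)(=O)C(F)(F)F)S(=O)(=O)C(F)(F)F
Why: Proposed new method: dienolate 11 adds to the acylsilane carbonyl of 9 (conjugate addition is blocked by the fully substituted β-carbon), alkoxide 12 undergoes a Brook 1,2-shift of silicon from carbon to oxygen that expands the oxasilolane to a six-membered 1,3,2-dioxasiline while the siloxyallyl anion closes 3-exo-trig onto the ketone, and the resulting cis-1,2-dialkenylcyclopropanolate 13 undergoes anionic oxy-Cope rearrangement through a boat transition state, so that C4–C5 arises in the addition and C8–C8a in the [3,3] shift that opens the cyclopropane into the seven-membered ring. The closest known reaction type is the Brook rearrangement-mediated [3+4] annulation of acyclic α,β-unsaturated acylsilanes with lithium enolates of alkenyl methyl ketones; new is only that silicon stays bonded to the C3 oxygen, which should speed the Brook shift because five-membered alkoxysilanes reach pentacoordination easily. The one lasting new stereocentre is quaternary C8a: the silicon bridge ties the C4 oxygen to the face of the C3–O bond as C4 pyramidalises, so the cyclopropane and then the C8–C8a bond can only form on the opposite face, the one that carries the isopropyl group, which is the relative configuration of the target. The step needs attack at C4 of the allyl anion instead of C8a (the [3+2] path) and a regiodefined enolate; the methyl-bearing, fully substituted C8a disfavours direct attack there, the vinyl group on the ketone opens the Cope path, and the Cope step itself places the enolate at C6=C7, where the triflimide traps it.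

Step 7
Reactants: 15 enol triflate
Product: 16 (3R,8aR)-6,8a-dimethyl-3-(propan-2-yl)-3,4-[(diphenylsilanediyl)bis(oxy)]-1,2,3,5,8,8a-hexahydroazulene
Conditions: MeMgBr, Fe(acac)3 (5 mol %), THF/NMP, −30 °C
Reagents that add atoms: methylmagnesium bromide, C[Mg]Br
Why: Iron-catalysed Kumada-type cross-coupling of an enol triflate with a methyl Grignard reagent is fast at low temperature, installs the C6 methyl group without moving the alkene, and should spare the silylene enol ether.

Step 8
Reactants: 16 silylene-bridged diene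
Product: 17 (3R,3aR,8aR)-3-hydroxy-6,8a-dimethyl-3-(propan-2-yl)-2,3,3a,5,8,8a-hexahydroazulen-4(1H)-one
Conditions: TBAF, AcOH, THF, 0 °C to rt
Reagents that add atoms: none
Why: Buffered fluoride cleaves both Si–O bonds without the acid that could ionise the allylic tertiary C3–O bond, and the C4 enolate is protonated at C3a, where the trans-fused epimer should prevail on equilibration because the acyl carbon sits trans to the isopropyl group and accepts a hydrogen bond from the cis C3 hydroxyl.

Step 9
Reactants: 17 ketol
Product: 18 jaeschkeanadiol, (3R,3aS,4S,8aR)-6,8a-dimethyl-3-(propan-2-yl)-1,2,3,3a,4,5,8,8a-octahydroazulene-3,4-diol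
Conditions: Me4NBH(OAc)3, MeCN/AcOH (1:1), −20 °C
Reagents that add atoms: none
Why: In this hydroxyl-directed reduction of a β-hydroxy ketone (Evans–Saksena reduction) the C3 alkoxyborohydride delivers hydride to the ketone face syn to the C3 oxygen, which should give the 1,3-anti diol with the (4S) carbinol.

Step 10
Reactants: 18 jaeschkeanadiol; 19 4-acetoxy-3-methoxybenzoic acid
Product: 20 (3R,3aS,4S,8aR)-3-hydroxy-6,8a-dimethyl-3-(propan-2-yl)-1,2,3,3a,4,5,8,8a-octahydroazulen-4-yl 4-acetoxy-3-methoxybenzoate
Conditions: DCC, DMAP (cat.), CH2Cl2, rt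
Reagents that add atoms: none
Why: Steglich esterification acylates the secondary C4 hydroxyl and leaves the hindered tertiary C3 hydroxyl free, the phenol being masked as its acetate so that the acid cannot self-condense; no stereocentre is affected.

Step 11
Reactants: 20 O-acetylteferin
Product: 21 teferin
Conditions: pyrrolidine, CH2Cl2, 0 °C to rt
Reagents that add atoms: none
Why: Aminolysis of the phenyl acetate by pyrrolidine is much faster than attack on the hindered alkyl benzoate, so the phenol should be released without loss or migration of the vanillate.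

**Compound list**

1 | (S)-(+)-terpinen-4-ol, (1S)-4-methyl-1-(propan-2-yl)cyclohex-3-en-1-ol | CC1=CC[C@](O)(C(C)C)CC1 | starting material
2 | triethyl{[(1S)-4-methyl-1-(propan-2-yl)cyclohex-3-en-1-yl]oxy}silane | CC1=CC[C@](O[Si](CC)(CC)CC)(C(C)C)CC1 | intermediate
3 | secondary ozonide (1,2,4-trioxolane) of 2, mixture at the ozonide carbons | CC12CC[C@@](O[Si](CC)(CC)CC)(C(C)C)CC(OO1)O2 | intermediate
4 | (3S)-6-oxo-3-(propan-2-yl)-3-[(triethylsilyl)oxy]heptanal | O=CC[C@](O[Si](CC)(CC)CC)(C(C)C)CCC(C)=O | intermediate
5 | (5R)-2-methyl-5-(propan-2-yl)-5-[(triethylsilyl)oxy]cyclopent-1-ene-1-carbaldehyde | O=CC1=C(C)CC[C@@]1(O[Si](CC)(CC)CC)C(C)C | intermediate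
6 | (5R)-5-hydroxy-2-methyl-5-(propan-2-yl)cyclopent-1-ene-1-carbaldehyde | O=CC1=C(C)CC[C@@]1(O)C(C)C | intermediate
7 | dilithium salt of the open-chain adduct, [(diethylamino)diphenylsilyl][(5R)-2-methyl-5-oxido-5-(propan-2-yl)cyclopent-1-en-1-yl]methanolate, mixture at the carbinol carbon | [Li+].[Li+].[O-]C(C1=C(C)CC[C@@]1([O-])C(C)C)[Si](N(CC)CC)(c1ccccc1)c1ccccc1 | intermediate
8 | (1R)-6-methyl-3,3-diphenyl-1-(propan-2-yl)-2-oxa-3-silabicyclo[3.3.0]oct-5-en-4-ol, both C4 epimers | OC1C2=C(C)CC[C@]2(C(C)C)O[Si]1(c1ccccc1)c1ccccc1 | intermediate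
9 | (1R)-6-methyl-3,3-diphenyl-1-(propan-2-yl)-2-oxa-3-silabicyclo[3.3.0]oct-5-en-4-one (cyclic acylsilane) | O=C1C2=C(C)CC[C@]2(C(C)C)O[Si]1(c1ccccc1)c1ccccc1 | intermediate
10 | 2-(trimethylsilyloxy)buta-1,3-diene | C=CC(=C)O[Si](C)(C)C | starting material
11 | lithium buta-1,3-dien-2-olate | [Li+].[O-]C(=C)C=C | intermediate
12 | lithium (1R)-6-methyl-4-(2-oxobut-3-en-1-yl)-3,3-diphenyl-1-(propan-2-yl)-2-oxa-3-silabicyclo[3.3.0]oct-5-en-4-olate, configuration at C4 open | [Li+].[O-]C1(CC(=O)C=C)C2=C(C)CC[C@]2(C(C)C)O[Si]1(c1ccccc1)c1ccccc1 | intermediate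
13 | silylene-bridged cis-1,2-dialkenylcyclopropanolate (spiro cyclopropane on the 1,3,2-dioxasiline, vinyl cis to the cyclopentenyl carbon, cyclopropane on the isopropyl face), lithium salt | [Li+].[O-][C@]1(C=C)C[C@]12O[Si](c3ccccc3)(c3ccccc3)O[C@@]3(C(C)C)CCC(C)=C23 | intermediate
14 | lithium (3R,8aR)-8a-methyl-3-(propan-2-yl)-3,4-[(diphenylsilanediyl)bis(oxy)]-1,2,3,5,8,8a-hexahydroazulen-6-olate | C[C@]12CC[C@]3(C(C)C)O[Si](c4ccccc4)(c4ccccc4)OC(=C13)CC([O-])=CC2.[Li+] | intermediate
15 | (3R,8aR)-8a-methyl-3-(propan-2-yl)-3,4-[(diphenylsilanediyl)bis(oxy)]-1,2,3,5,8,8a-hexahydroazulen-6-yl trifluoromethanesulfonate | C[C@]12CC[C@]3(C(C)C)O[Si](c4ccccc4)(c4ccccc4)OC(=C13)CC(OS(=O)(=O)C(F)(F)F)=CC2 | intermediate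
16 | (3R,8aR)-6,8a-dimethyl-3-(propan-2-yl)-3,4-[(diphenylsilanediyl)bis(oxy)]-1,2,3,5,8,8a-hexahydroazulene | C[C@]12CC[C@]3(C(C)C)O[Si](c4ccccc4)(c4ccccc4)OC(=C13)CC(C)=CC2 | intermediate
17 | (3R,3aR,8aR)-3-hydroxy-6,8a-dimethyl-3-(propan-2-yl)-2,3,3a,5,8,8a-hexahydroazulen-4(1H)-one | O=C2CC(C)=CC[C@@]3(C)CC[C@@](O)(C(C)C)[C@H]23 | intermediate
18 | jaeschkeanadiol, (3R,3aS,4S,8aR)-6,8a-dimethyl-3-(propan-2-yl)-1,2,3,3a,4,5,8,8a-octahydroazulene-3,4-diol | O[C@H]2CC(C)=CC[C@@]3(C)CC[C@@](O)(C(C)C)[C@H]23 | intermediate
19 | 4-acetoxy-3-methoxybenzoic acid | COc1cc(C(=O)O)ccc1OC(C)=O | starting material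
20 | (3R,3aS,4S,8aR)-3-hydroxy-6,8a-dimethyl-3-(propan-2-yl)-1,2,3,3a,4,5,8,8a-octahydroazulen-4-yl 4-acetoxy-3-methoxybenzoate | COc1cc(C(=O)O[C@H]2CC(C)=CC[C@@]3(C)CC[C@@](O)(C(C)C)[C@H]23)ccc1OC(C)=O | intermediate
21 | teferin, (3R,3aS,4S,8aR)-3-hydroxy-6,8a-dimethyl-3-(propan-2-yl)-1,2,3,3a,4,5,8,8a-octahydroazulen-4-yl 4-hydroxy-3-methoxybenzoate | COc1cc(C(=O)O[C@H]2CC(C)=CC[C@@]3(C)CC[C@@](O)(C(C)C)[C@H]23)ccc1O | target

**Count**

Total step count: 11. Longest linear sequence: 11 steps (1 to 21).

**Steps most likely to fail**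

Step 6 (carries the label). The tethered α-silyl alkoxide may not pass cleanly through the Brook shift and ring closure: the enolate may attack silicon, a proton may be transferred from the C6 methyl group of 9, or the allyl anion may close at C8a. The bridge may also slow the Cope step. The fallback is the untethered Brook-mediated annulation of an acyclic acylsilane, which is known chemistry. It sets out from 5, which is isolated by leaving out the acid stage of step 3. PhMe2SiLi (THF, −78 °C) adds to the aldehyde to give the α-silyl carbinol F1, and Swern oxidation gives the acylsilane F2. Treatment with 11 (−80 to −30 °C) and then the pyridyl triflimide gives the enol triflate F3. Here C8a is set only by the steric bias of the C3 substituents, so diastereomers may have to be separated. MeMgBr with Fe(acac)3 gives the bis-silyl diene F4, and TBAF/AcOH removes both silyl groups and returns to the route at 17.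

Step 4. The α-silyl alkoxide may undergo Brook rearrangement before the quench, or ring closure at the hindered tertiary hydroxyl may stay incomplete. The fallback is the dithiane route to acylsilanes, from 6 to 9. Propane-1,3-dithiol and MgBr2·OEt2 convert 6 into the dithiane F5. Two equivalents of n-BuLi and then Ph2SiCl2 close the ring by C- and O-silylation to the spiro dithiane F6. I2 and NaHCO3 in aqueous acetone unmask the carbonyl group and return to the route at 9.

Step 8. Control of the C3a configuration on ketonisation may be poor, and forcing equilibration on the free ketol risks retro-aldol cleavage or dehydration. The fallback unmasks the ketone in two stages through a protected ketol. It sets out from 16: one equivalent of MeLi (THF, −78 °C) cleaves only the enol Si–O bond, and protonation of the enolate gives the O-silyl ketone F7, in which retro-aldol is not possible. A mild amine base equilibrates C3a, and TBAF/AcOH then frees the hydroxyl and returns to the route at 17.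

Further compounds
F1 | step 6 | [dimethyl(phenyl)silyl]{(5R)-2-methyl-5-(propan-2-yl)-5-[(triethylsilyl)oxy]cyclopent-1-en-1-yl}methanol, mixture at the carbinol carbon | OC(C1=C(C)CC[C@@]1(O[Si](CC)(CC)CC)C(C)C)[Si](C)(C)c1ccccc1
F2 | step 6 | [dimethyl(phenyl)silyl]{(5R)-2-methyl-5-(propan-2-yl)-5-[(triethylsilyl)oxy]cyclopent-1-en-1-yl}methanone | O=C(C1=C(C)CC[C@@]1(O[Si](CC)(CC)CC)C(C)C)[Si](C)(C)c1ccccc1
F3 | step 6 | (3R,8aR)-4-{[dimethyl(phenyl)silyl]oxy}-8a-methyl-3-(propan-2-yl)-3-[(triethylsilyl)oxy]-1,2,3,5,8,8a-hexahydroazulen-6-yl trifluoromethanesulfonate | C[C@]12CC[C@@](O[Si](CC)(CC)CC)(C(C)C)C1=C(O[Si](C)(C)c1ccccc1)CC(OS(=O)(=O)C(F)(F)F)=CC2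
F4 | step 6 | (3R,8aR)-4-{[dimethyl(phenyl)silyl]oxy}-6,8a-dimethyl-3-(propan-2-yl)-3-[(triethylsilyl)oxy]-1,2,3,5,8,8a-hexahydroazulene | C[C@]12CC[C@@](O[Si](CC)(CC)CC)(C(C)C)C1=C(O[Si](C)(C)c1ccccc1)CC(C)=CC2
F5 | step 4 | (1R)-2-(1,3-dithian-2-yl)-3-methyl-1-(propan-2-yl)cyclopent-2-en-1-ol | S1CCCSC1C1=C(C)CC[C@@]1(O)C(C)C
F6 | step 4 | (1R)-6-methyl-3,3-diphenyl-1-(propan-2-yl)-2-oxa-3-silabicyclo[3.3.0]oct-5-ene-4-spiro-2'-(1,3-dithiane) | CC(C)[C@]12CCC(C)=C1C1(SCCCS1)[Si](c1ccccc1)(c1ccccc1)O2
F7 | step 8 | (3R,3aR,8aR)-6,8a-dimethyl-3-{[methyl(diphenyl)silyl]oxy}-3-(propan-2-yl)-2,3,3a,5,8,8a-hexahydroazulen-4(1H)-one | O=C2CC(C)=CC[C@@]3(C)CC[C@@](O[Si](C)(c4ccccc4)c4ccccc4)(C(C)C)[C@H]23
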